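Follow the charge.

the same everywhere: electrophile 0.050 M; nucleophile 0.125 M

|  | temperature | remark | time |
|---|---|---|---|
| ash | 25 °C | the very flask that is asked about, followed so far |  |
| alder | 20 °C | run made earlier |  |
| flask | 25 °C |  | 2.0 h |

- ash (time / min: product / %, electrophile / %): 20.0: 40.8, 4.4; 40.0: 41.4, 2.6; 60.0: 44.6, 0.9; 80.0: 46.6, 2.1; 90.0: 47.3, 0; 120: 48.7, 1.0
- alder (time / min: product / %, electrophile / %): 20.0: 39.8, 9.7; 40.0: 44.9, 2.3; 60.0: 46.4, 1.1; 80.0: 47.4, 0.6; 90.0: 49.8, 1.4; 120: 50.6, 0.6

(readings scatter by 1 percentage point)

- eta: change nothing and wait 40 min more
- gamma: at 2.0 h add nucleophile, 50.0% of the amount charged, then wait 40 min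
- beta: at 2.0 h raise the temperature by 25 K, then wait 40 min
- delta: at 2.0 h add electrophile, 50.0% of the amount charged, then wait 40 min

- what is added takes up no volume worth counting
- the numbers in the tables scatter by 1 percentage point (one standard deviation)
- a reading or a percentage of product counts all its forms, free or not
- a reading of electrophile is of its free form alone

- product, in percent of the electrophile first charged, at 2.0 h
- the option that brings most further product ("none" if no option brings more than 2 percentage points) (eta / gamma / beta / delta / none)
- product present, in percent of the electrophile first charged, after eta
- product present, in percent of the electrophile first charged, after gamma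

In the ash run at 20.0 min, product reads 40.8% and free electrophile 4.4%, so 54.8% of the charge stands in neither reading. Divide the product gained over the first 20.0 min by the charge hidden over the same stretch and the clock leaves the comparison, which gives one cumulative ratio, 0.745. This is the early branching ratio, the fraction of charge won as product per fraction hidden over that stretch, a selectivity factor read at this nucleophile charge and carrying the scatter of the readings. So a fraction 0.427 of the electrophile that had branched by then stood as product.

The ratio is no constant of the run, for the same division at 120 min gives 0.968, so what follows is an estimate: two views apply the early fraction to different stocks. The dose view takes the fresh electrophile of delta, 50.0% of the charge, which is worth 21 percentage points. The forecast stands here: it names delta, with 48.7% now, 50.7% after eta and 51.8% after gamma, and it holds that “Temperature barely matters, since alder and ash look alike”.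

The heat view takes the ash run's hidden fraction at 120 min, 50.3%, as a reservoir, worth 21 points if it opens within 40 min. Its grounds are that product still climbs from 44.6% to 48.7% between 60.0 min and 120 min, and that free electrophile at 20.0 min reads twice as high at 20 °C as at 25 °C. This reckoning leaves the two stocks about equal, whereas the forecast ranks delta first, so the open point is whether a rise of 25 K reaches the reservoir in time.

The flask gives 49.7% at 2.0 h, and the best option is beta: it gains 22 points, against 18 points for delta, 4.5 points for gamma and 2.9 points for eta, leaving 52.6% after eta and 54.1% after gamma. At 120 min the dormant form holds 47.8%, which at the fraction 0.427 is worth 20 points. The dose view has its region too: with the dose multiplied by 3, delta gains 41 points, more than beta.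

    electrophile ⇌ dormant form (K = 27.0, k = 0.130 min⁻¹, Ea = 94.0 kJ mol⁻¹, ΔH = −19.0 kJ mol⁻¹)
    electrophile + product ⇌ idle adduct, settled at all times (K = 48.0 M⁻¹, ΔH = −20.0 kJ mol⁻¹)
    nucleophile + acid set free ⇌ protonated nucleophile, settled at all times (K = 7200 M⁻¹, ΔH = −8.00 kJ mol⁻¹)
    electrophile + nucleophile → acid set free + product (k = 0.860 M⁻¹ min⁻¹, Ea = 50.0 kJ mol⁻¹)
    (constants at 25 °C)

Take the neighbour flask with 0.050 M of nucleophile. Scaled with the nucleophile charge, the early branching ratio becomes 0.298, which as an estimate puts 23.0% of that flask's charge in product. The computed flask holds 25.9% product and 70.5% dormant form at 120 min.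

(All runs stem from a simulated flask on assumed constants, noise included.)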